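The runs are calculated with made-up constants.

| setting | teal | blue | grey | flask |
|---|---|---|---|---|
| electrophile | 0.22 M (fed, over 20 h) | 0.35 M (fed, over 20 h) | 0.16 M (fed, over 20 h) | 0.16 M (fed, over 20 h) |
| free base | 0.128 M | 0.128 M | 0.19 M | 0.128 M |
| gas | 19 mM (held) | 19 mM (held) | 19 mM (held) | 19 mM (held) |
| remark | run made earlier | run made earlier | run made earlier |  |
| time |  |  |  | 20 h |

| run | time / h | electrophile / % | product / % |
|---|---|---|---|
| teal | 1.50 | 7.9 | 0.4 |
| teal | 2.50 | 13.0 | 0.5 |
| teal | 4.00 | 19.3 | 1.3 |
| teal | 8.00 | 38.6 | 2.5 |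
| teal | 12.0 | 55.7 | 4.4 |
| teal | 20.0 | 87.3 | 12.2 |
| blue | 1.50 | 8.0 | 0 |
| blue | 2.50 | 12.0 | 0.5 |
| blue | 4.00 | 18.9 | 0 |
| blue | 8.00 | 38.0 | 2.5 |
| blue | 12.0 | 55.6 | 4.4 |
| blue | 20.0 | 89.9 | 10.8 |
| grey | 1.50 | 8.1 | 0 |
| grey | 3.00 | 15.0 | 0.1 |
| grey | 6.00 | 27.9 | 0.7 |
| grey | 10.0 | 46.6 | 2.4 |
| grey | 20.0 | 86.6 | 12.9 |

(standard deviation of a reading: 0.5 percentage points)
- at the start none of the gas is in solution
- percentages count the whole charge, also what has not yet gone in
- the earlier runs do not show how much of nucleophile is bound; that part of a forecast is a guess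
- part of the electrophile that has reacted at 20 h
- share of free nucleophile in free nucleophile and protonated nucleophile together, at 20 h

- Each unit of product, I assumed, sets free one unit of acid, and the free base and the nucleophile share that acid.
- For c in the flask I took the grey reading, 12.9 %, as grey had the flask's electrophile charge; teal, with more electrophile, gave 12.2 %.
- That makes 20.6 mM of acid in the flask, and 16.1 % of the free base charged; this ratio, acid made over free base charged, is the acid load L.
- The flask's free base stood well above that acid, as an acid scavenger should.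
- The runs do not show how tightly each partner binds acid, so I assumed equal binding, which gives both the same free share.
- With the nucleophile pool counted as nothing, my lower bound on fr was 1 − L, 83.9 %; with the pool counted at the gas level, 19 mM, my upper bound was 86.0 %.
- The forecast gave c = 12.9 %, level with my figure, and fr = 60 %, below my bracket: “Excess base suggests mostly free, but this is a guess.”
- The flask gave c = 12.8 % and fr = 83.8 %, which is 24 percentage points above the forecast and on my lower edge.

    nucleophile + acid set free ⇌ protonated nucleophile, settled at all times (K = 3.30 × 10⁵ L mol⁻¹)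
    acid set free + free base ⇌ salt of the base, settled at all times (K = 2.90 × 10⁵ L mol⁻¹)
    gas ⇌ nucleophile, rate k3*(csat - [nucleophile]) (kL = 0.350 h⁻¹)
    nucleophile ⇌ dormant form (K = 6.20, k = 0.270 h⁻¹)
    electrophile + nucleophile → acid set free + product (k = 1.40 L mol⁻¹ h⁻¹)

- At 20.0 h the flask held 0.0186 M of salt of the base against 0.00190 M of protonated nucleophile, about ten times as much, so the free base carried the acid, and L, now 16.0 %, left 84.0 %. The flask's L stayed that small partly because of the hold-up by the transfer of gas to nucleophile, together with the time allowed: without the hold-up c stood at 22.4 %, and at 200 h it stood at 97.8 %. The neighbour flask tests this with 0.051 M of free base and c = 12.5 %: its L is 39.3 %, so its bracket runs from 60.7 % to 71.4 %, and its fr stood at 67.0 %.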